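**Analysis of the target**

Target 26 has no fused or bridged ring: two benzene rings are joined through one ether oxygen. Ring A is a benzoic acid (C1–CO2H) with a methoxy group at C2, the (1R)-1,3-dihydroxy-3-methylbutyl chain at C3 and the aryloxy oxygen at C6. Ring B carries that oxygen at C1', a free hydroxyl at C2', a methyl group at C4' and a hydroxymethyl group at C6'. The only stereocentre is the benzylic carbinol carbon of the side chain (R); it is isolated from all other functionality, so its configuration must come from a reagent. Several groups are sensitive: the benzylic alcohol lies para to the ether oxygen and ionises easily under acid, the tertiary alcohol 1,3 to it can dehydrate, the ring B phenol next to the ether oxygen is oxidisable, and the 2,6-disubstituted benzoic acid is so hindered that an ester at C1 would be hard to hydrolyse. The main difficulty is the ether bond: it joins the oxygen of a 2,6-disubstituted phenol (ring B) to a carbon of a ring A that bears four contiguous substituents, which is a poor case for intermolecular aryl ether formation. The strategy rests on one observation: the ether oxygen is ortho to the carboxyl carbon on ring A (C6 beside C1) and ortho to the free hydroxyl on ring B (C1' beside C2'). If the carboxyl carbon is bonded in thought to C1', the result is a benzophenone with a hydroxyl ortho to the carbonyl on each ring, which can pass through a spiro dienone and reopen to exactly this ether, acid and phenol.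

**Retrosynthetic reasoning**

26 from 25. The last operation is removal of the two silyl ethers on the tertiary alcohol and on the C6' hydroxymethyl group. Both are cleaved under the same non-acidic conditions, so the ionisable benzylic carbinol is never exposed to acid once it exists.

25 from 24. The C–H bond at the carbinol carbon is cut, leading back to the aryl ketone 24. The forward reaction is a catalyst-controlled asymmetric transfer hydrogenation. It is placed late because the ketone is needed earlier: para to the ring A phenol, it makes that ring harder to oxidise in the key step. Placing it late also means that no stereocentre has to survive the oxidations.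

24 from 23. The carboxyl carbon of 24 is reconnected to C1' of ring B, which gives the spiro dienone 23. Forward, a hydrolytic retro-Claisen cleavage breaks the bond between the five-ring ketone and C1'; ring B leaves as its phenoxide and regains aromaticity. This one cut produces the ether, the free acid (no ester to hydrolyse) and the C2' hydroxyl together.

23 from 22. The O–C1' bond is cut, giving the 2,2'-dihydroxybenzophenone 22. Forward, oxidation of the ring B phenol lets the ring A phenol oxygen add to C1' and close the five-membered ring. The hindered C–O bond is thus made intramolecularly, with the two rings held together by the carbonyl carbon.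

22 from 17 (through 21, 20, 19 and 18). These steps only adjust protecting groups and oxidation level. The phenols are carried as methoxymethyl ethers because those ethers are needed as directing groups. Both ketones are carried as carbinols so that organolithium chemistry is possible, and they are oxidised together in one step. The tertiary alcohol is silylated before the phenols are released, so that the retro-Claisen step does not meet a free β-hydroxy ketone.

17 from 7 and 15. The bond between C1 of ring A and the carbinol carbon is cut. C1 lies between the methoxy and methoxymethoxy oxygens of 7, so deprotonation there gives aryllithium 16 reliably. Aldehyde 15 has no α-hydrogen and accepts hindered nucleophiles. Cutting on the ring B side instead would need a ring A aldehyde and one more step on that branch.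

7 from 1 and 3 (through 6, 5, 4 and 2). The side chain is cut between the carbinol carbon and its CH2 group: the methallyl nucleophile 4, made from 3, adds to aldehyde 2. Markovnikov hydration of the 1,1-disubstituted alkene of 5 gives the tertiary alcohol of 6. The diol is tied up as the cyclic acetal 7 so that no alkoxide competes as a directing group during lithiation.

15 from 8 (through 14, 13, 12, 11, 10 and 9). C1' of ring B lies between the hydroxymethyl carbon and the oxygen-bearing carbon of 10. The benzylic alkoxide and the methoxymethoxy group direct lithiation there together (11). The position is first held by iodine (12), the alcohol is silylated (13), and only then is the formyl group introduced through 14. Direct formylation of 11 would give a hydroxy aldehyde that closes to a lactol and could not be silylated cleanly.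

**Alternatives that were turned down**

Alternative 1: Ring B is built instead of bought, by cutting C3'–C4' and C1'–C6'.
- Forward key step: the allyl 4-aryloxyacetoacetate A1 adds through C3' to the β-carbon of methyl (E)-2-oxopent-3-enoate A2, and the aryloxy-bearing C1' then condenses on the C6' keto group to give the 2-aryloxycyclohexenone A3. Decarboxylation of the allyl ester, dehydrogenation to the phenol, ester reduction and deprotection would follow.
- For: the hindered ether bond is made by simple O-alkylation at an sp3 carbon. Every ring B substituent is fixed by the connectivity of A1 and A2. The R carbinol can be set early and carried as its acetonide. No dearomatised intermediate is involved.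
- Against: adducts of 1,3-dicarbonyl compounds with β,γ-unsaturated α-keto esters tend to close through the enol oxygen to dihydropyran hemiketals, not through carbon. C1' is the least acidic carbon of A1. Aromatisation needs a separate oxidation. The tert-butyl ester of the hindered acid must be removed with acid while the ionisable benzylic carbinol is present. The ring A phenol needed for A1 requires the same lithiation chemistry as 16, and about six steps follow the annulation.
- Comparison: it is stronger in the certainty of ring B regiochemistry and in needing no late asymmetric reduction. The chosen route instead takes both rings from commercial arenes and obtains ether, acid and phenol from one intermediate (23).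

Alternative 2: The C6–O and C1–CO2H bonds are both cut, with ring A as an aryne.
- Forward key step: fluoride releases the C1–C6 aryne from the ortho-silylaryl triflate A4. The phenoxide of ring B phenol A5 adds at C6, the methoxy group at C2 favouring negative charge at C1, and the C1 aryl anion is trapped by carboxylation to give A6.
- For: it is the most convergent plan. The methoxy group sets the regiochemistry, the acid appears directly, the stereocentre is in place beforehand, and only deprotections remain.
- Against: three components compete. The C1 anion can be protonated by any phenol present faster than it is carboxylated. The phenoxide of A5 is 2,6-disubstituted and is reversibly carbonated under the same conditions. A4 is a contiguously tetrasubstituted arene that takes about as long to make as ring A of 22. The final acetonide removal needs acid on a benzylic carbinol para to an aryloxy group.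
- Comparison: it is stronger on convergence and on the number of steps after the key step. The chosen route offers an intramolecular C–O closure with the carboxyl carbon already attached, so there is no competition for an aryl anion, and a non-acidic final deprotection.

Alternative 3: Ring A is cut into a four-carbon vinylketene unit (C2–C5) and a two-carbon alkyne (C1, C6) that already carries the ring B oxygen.
- Forward key step: irradiation of the diazo enone A7 gives a vinylketene by Wolff rearrangement. It adds to the aryloxyalkyne A8 in a [2+2] cycloaddition; four-electron ring opening and six-electron closure then give phenol A9. O-Methylation, removal of the p-methoxybenzyl group, two-stage oxidation of the C1 CH2OH to the acid and three deprotections would follow.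
- For: the polarity of the ynol ether dictates the substitution pattern of ring A. The ether is never formed at a hindered aromatic carbon. The stereocentre comes from a small building block.
- Against: A8 is an aryl alkynyl ether of a 2,6-disubstituted phenol, which needs a multistep preparation and is labile. The photochemical step can be eroded by E/Z isomerisation of the enone and by ketene dimerisation. At least six steps follow the annulation, making this the longest route.
- Comparison: it is stronger on regiochemical certainty for ring A. The chosen route needs only three steps after its key step and uses aromatic starting materials for both rings.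

Key step: step 15

Assumption: every carbinol, benzhydrol and spiro centre formed before step 17 is taken as racemic or as a diastereomer mixture, because each is erased by oxidation or ring opening before the R carbinol is set.

**Route**

Step 1
Reactants: 1 4-hydroxy-2-methoxybenzaldehyde
Product: 2 2-methoxy-4-(methoxymethoxy)benzaldehyde
Conditions: MOMCl, iPr2NEt, CH2Cl2, 0 °C to rt
Reagents that add atoms: chloromethyl methyl ether (MOMCl), COCCl
Why: O-alkylation of the acidic para-formyl phenol (Williamson-type); the methoxymethyl ether protects the phenol and later directs lithiation to the carbon between the two ring oxygens.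

Step 2
Reactants: 2 2-methoxy-4-(methoxymethoxy)benzaldehyde; 3 3-chloro-2-methylprop-1-ene
Product: 5 rac-1-[2-methoxy-4-(methoxymethoxy)phenyl]-3-methylbut-3-en-1-ol, via methallylmagnesium chloride 4 (not isolated)
Conditions: 3, Mg, THF, 0 °C; then 2, -78 to 0 °C
Reagents that add atoms: none
Why: Grignard addition of an allylic magnesium reagent to an aromatic aldehyde; the aldehyde has no α-hydrogen and the new carbinol centre need not be controlled because it is oxidised in step 12.

Step 3
Reactants: 5 rac-1-[2-methoxy-4-(methoxymethoxy)phenyl]-3-methylbut-3-en-1-ol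
Product: 6 rac-1-[2-methoxy-4-(methoxymethoxy)phenyl]-3-methylbutane-1,3-diol
Conditions: Co(acac)2 (cat.), PhSiH3, O2 (1 atm), THF, rt
Reagents that add atoms: dioxygen, O=O
Why: Mukaiyama hydration; hydrogen-atom transfer to the 1,1-disubstituted alkene gives the tertiary radical, which is trapped by oxygen and reduced to the tertiary alcohol (Markovnikov), under neutral conditions that leave the electron-rich benzylic alcohol untouched.

Step 4
Reactants: 6 rac-1-[2-methoxy-4-(methoxymethoxy)phenyl]-3-methylbutane-1,3-diol
Product: 7 rac-6-[2-methoxy-4-(methoxymethoxy)phenyl]-2,2,4,4-tetramethyl-1,3-dioxane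
Conditions: 2-methoxypropene, PPTS (cat.), CH2Cl2, 0 °C
Reagents that add atoms: 2-methoxypropene, C=C(C)OC
Why: Kinetic acetonide formation from the 1,3-diol with an enol ether; both hydroxyls are masked in one step so that no alkoxide can direct lithiation to the wrong ring position in step 10.

Step 5
Reactants: 8 3-hydroxy-5-methylbenzoic acid
Product: 9 methoxymethyl 3-(methoxymethoxy)-5-methylbenzoate
Conditions: MOMCl (2.5 equiv), iPr2NEt, CH2Cl2, 0 °C to rt
Reagents that add atoms: chloromethyl methyl ether (MOMCl), COCCl
Why: Double O-alkylation of phenol and carboxylate; the ester is only a transient activation for the reduction in step 6, while the aryl ether is kept as protecting and directing group.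

Step 6
Reactants: 9 methoxymethyl 3-(methoxymethoxy)-5-methylbenzoate
Product: 10 [3-(methoxymethoxy)-5-methylphenyl]methanol
Conditions: LiAlH4, THF, 0 °C
Reagents that add atoms: none
Why: Hydride reduction of the ester to the benzyl alcohol; the aryl methoxymethyl ether is inert to LiAlH4.

Step 7
Reactants: 10 [3-(methoxymethoxy)-5-methylphenyl]methanol
Product: 12 [2-iodo-3-(methoxymethoxy)-5-methylphenyl]methanol, via dilithiated benzyl alkoxide 11 (not isolated)
Conditions: n-BuLi (2.3 equiv), TMEDA, Et2O, 0 °C to rt; then I2, THF, -78 °C to rt
Reagents that add atoms: iodine, II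
Why: Directed ortho-metalation; the lithium alkoxide and the methoxymethoxy group flank C2 and cooperate to make it the most acidic ring position, and iodine traps the aryllithium. The iodide is chosen over direct formylation because the hydroxy aldehyde would close to a lactol.

Step 8
Reactants: 12 [2-iodo-3-(methoxymethoxy)-5-methylphenyl]methanol
Product: 13 tert-butyl{[2-iodo-3-(methoxymethoxy)-5-methylphenyl]methoxy}diphenylsilane
Conditions: TBDPSCl, imidazole, DMF, rt
Reagents that add atoms: tert-butyl(chloro)diphenylsilane, CC(C)(C)[Si](Cl)(c1ccccc1)c1ccccc1
Why: Standard silylation of a primary alcohol; the bulky silyl ether is kept to the end and later shields the dienone of 23.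

Step 9
Reactants: 13 tert-butyl{[2-iodo-3-(methoxymethoxy)-5-methylphenyl]methoxy}diphenylsilane
Product: 15 2-{[tert-butyl(diphenyl)silyl]oxymethyl}-6-(methoxymethoxy)-4-methylbenzaldehyde, via arylmagnesium chloride 14 (not isolated)
Conditions: i-PrMgCl·LiCl, THF, -20 °C; then DMF, -20 °C to rt
Reagents that add atoms: N,N-dimethylformamide, CN(C)C=O
Why: Iodine–magnesium exchange followed by formylation with a formamide; the magnesium reagent is preferred to the aryllithium because it does not undergo silyl migration from the neighbouring benzylic oxygen to carbon.

Step 10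
Reactants: 7 rac-6-[2-methoxy-4-(methoxymethoxy)phenyl]-2,2,4,4-tetramethyl-1,3-dioxane; 15 2-{[tert-butyl(diphenyl)silyl]oxymethyl}-6-(methoxymethoxy)-4-methylbenzaldehyde
Product: 17 {2-[(tert-butyldiphenylsilyl)oxymethyl]-6-(methoxymethoxy)-4-methylphenyl}[2-methoxy-6-(methoxymethoxy)-3-(2,2,6,6-tetramethyl-1,3-dioxan-4-yl)phenyl]methanol (diastereomer mixture), via ring A aryllithium 16 (not isolated)
Conditions: 7, n-BuLi, TMEDA, THF, 0 °C; then 15, -78 to -20 °C
Reagents that add atoms: none
Why: Directed ortho-metalation at the ring A carbon between the methoxy and methoxymethoxy groups, then 1,2-addition to the non-enolisable aldehyde; this is the standard entry to tetra-ortho-substituted benzhydrols, and the new carbinol centre is oxidised away in step 12.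

Step 11
Reactants: 17 the benzhydrol from step 10
Product: 18 1-[3-({2-[(tert-butyldiphenylsilyl)oxymethyl]-6-(methoxymethoxy)-4-methylphenyl}(hydroxy)methyl)-2-methoxy-4-(methoxymethoxy)phenyl]-3-methylbutane-1,3-diol (diastereomer mixture)
Conditions: AcOH/THF/H2O (3:1:1), 40 °C
Reagents that add atoms: none
Why: Acetal hydrolysis; the tetramethyl dioxane is strained by a 1,3-diaxial methyl pair and should open under conditions that leave the aryl methoxymethyl ethers and the silyl ether intact. Water as nucleophile means that any ionisation of the benzylic carbinols only returns the alcohols.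

Step 12
Reactants: 18 the triol from step 11
Product: 19 1-[3-{2-[(tert-butyldiphenylsilyl)oxymethyl]-6-(methoxymethoxy)-4-methylbenzoyl}-2-methoxy-4-(methoxymethoxy)phenyl]-3-hydroxy-3-methylbutan-1-one
Conditions: Dess–Martin periodinane (3 equiv), NaHCO3, CH2Cl2, rt
Reagents that add atoms: none
Why: Dess–Martin oxidation of both secondary benzylic alcohols in one operation; the tertiary alcohol cannot be oxidised and the buffered, non-basic medium avoids retro-aldol cleavage of the β-hydroxy ketone.

Step 13
Reactants: 19 the diketone alcohol from step 12
Product: 20 1-[3-{2-[(tert-butyldiphenylsilyl)oxymethyl]-6-(methoxymethoxy)-4-methylbenzoyl}-2-methoxy-4-(methoxymethoxy)phenyl]-3-methyl-3-(triethylsilyloxy)butan-1-one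
Conditions: TESOTf, 2,6-lutidine, CH2Cl2, -78 to 0 °C
Reagents that add atoms: triethylsilyl trifluoromethanesulfonate, CC[Si](CC)(CC)OS(=O)(=O)C(F)(F)F
Why: Silylation of a tertiary alcohol with a silyl triflate; the ether blocks retro-aldol fragmentation in the basic step 16 and is removed together with the other silyl group at the end.

Step 14
Reactants: 20 the triethylsilyl ether from step 13
Product: 22 1-[3-{2-[(tert-butyldiphenylsilyl)oxymethyl]-6-hydroxy-4-methylbenzoyl}-4-hydroxy-2-methoxyphenyl]-3-methyl-3-(triethylsilyloxy)butan-1-one, via bis(trimethylsilyl) aryl ether 21 (not isolated)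
Conditions: TMSOTf, 2,2'-bipyridyl, CH2Cl2, 0 °C to rt; then H2O
Reagents that add atoms: none
Why: Silyl triflate/bipyridyl cleavage of aromatic methoxymethyl ethers; the acetal is activated as a pyridinium salt and the phenols emerge as trimethylsilyl ethers that hydrolyse on contact with water. The medium stays non-acidic, so the tertiary triethylsilyl ether and the primary silyl ether should survive.

Step 15
Reactants: 22 the 2,2'-dihydroxybenzophenone from step 14
Product: 23 rac-6'-[(tert-butyldiphenylsilyl)oxymethyl]-4-methoxy-4'-methyl-5-[3-methyl-3-(triethylsilyloxy)butanoyl]-3H-spiro[1-benzofuran-2,1'-cyclohexa-3',5'-diene]-2',3-dione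
Conditions: graphite anode, platinum cathode, divided cell, constant current (about 2.1 F per mol), LiClO4, 2,6-lutidine, MeCN/HFIP (9:1), 0 °C
Reagents that add atoms: none
Why: The ring B phenol gives up an electron at the anode and its proton to the base; the phenoxyl radical is oxidised further to a phenoxonium ion with positive charge at C1', C3' and C5'. The ring A phenol oxygen, held over C1' by the benzophenone carbonyl, adds there and loses its proton to give 23. The closest known reaction type is the oxidative phenol coupling of 2,2'-dihydroxybenzophenones to grisadienediones, here in its less common ortho-dienone form and driven by an electrode. The one ring formed is the five-membered benzofuranone, closed in a 5-exo-trig mode onto the ring B π system. The spiro carbon C1' is the only new stereocentre; it forms racemic and needs no control because it returns to sp2 in step 16. Ring B, not ring A, must be oxidised: the ring A phenol carries a para-acyl and an ortho-aroyl group, while the ring B phenol has one acyl and two alkyl groups, so a low current density should keep the electrolysis on the ring B oxidation. C1' must be the site of attack: C3' and C5' cannot be reached by the tethered oxygen, and the weakly nucleophilic medium and low substrate concentration disfavour capture by solvent or a second molecule. The product has no free phenol and should not be oxidised further; the bulky silyloxymethyl group at C6' and the methyl at C4' should slow [4+2] dimerisation of the dienone, which is taken into step 16 without storage.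

Step 16
Reactants: 23 the spiro dienone from step 15
Product: 24 6-{2-[(tert-butyldiphenylsilyl)oxymethyl]-6-hydroxy-4-methylphenoxy}-2-methoxy-3-[3-methyl-3-(triethylsilyloxy)butanoyl]benzoic acid
Conditions: LiOH, THF/H2O (4:1), 0 °C; then dilute HCl to pH 3, 0 °C
Reagents that add atoms: lithium hydroxide, [Li+].[OH-]
Why: Retro-Claisen cleavage of a non-enolisable 1,3-diketone; hydroxide adds to the strained five-ring ketone and the bond to C1' breaks because ring B leaves as an aromatic phenoxide. Cleavage on the dienone side would release no comparable aromatisation energy, and the low temperature is chosen to avoid β-elimination in the side chain.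

Step 17
Reactants: 24 the keto acid from step 16
Product: 25 6-{2-[(tert-butyldiphenylsilyl)oxymethyl]-6-hydroxy-4-methylphenoxy}-3-[(1R)-1-hydroxy-3-methyl-3-(triethylsilyloxy)butyl]-2-methoxybenzoic acid
Conditions: RuCl(p-cymene)[(R,R)-TsDPEN] (cat.), HCO2H/Et3N (5:2), DMF, 40 °C
Reagents that add atoms: none
Why: Noyori-type asymmetric transfer hydrogenation of an aryl alkyl ketone; the ruthenium hydride and the N–H of the ligand are delivered to the carbonyl face on which the aryl group can lie against the η6-arene. With the (R,R) ligand this gives the R carbinol, by analogy with acetophenone and with the same priority order (OH, aryl, CH2, H). The triethylamine/formic acid medium tolerates the free acid and phenol.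

Step 18
Reactants: 25 the R carbinol from step 17
Product: 26 3-[(1R)-1,3-dihydroxy-3-methylbutyl]-6-[2-hydroxy-6-(hydroxymethyl)-4-methylphenoxy]-2-methoxybenzoic acid
Conditions: TBAF (excess), THF, 0 °C to rt
Reagents that add atoms: none
Why: Fluoride-induced cleavage of both silyl ethers, driven by the Si–F bond; the conditions are non-acidic and non-oxidising, so the benzylic R carbinol is not ionised and its configuration is kept.

**Compound list**

1 | 4-hydroxy-2-methoxybenzaldehyde | COc1cc(O)ccc1C=O | starting material
2 | 2-methoxy-4-(methoxymethoxy)benzaldehyde | COCOc1ccc(C=O)c(OC)c1 | intermediate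
3 | 3-chloro-2-methylprop-1-ene | C=C(C)CCl | starting material
4 | methallylmagnesium chloride | C=C(C)C[Mg]Cl | intermediate (not isolated)
5 | rac-1-[2-methoxy-4-(methoxymethoxy)phenyl]-3-methylbut-3-en-1-ol | COCOc1ccc(C(O)CC(C)=C)c(OC)c1 | intermediate
6 | rac-1-[2-methoxy-4-(methoxymethoxy)phenyl]-3-methylbutane-1,3-diol | COCOc1ccc(C(O)CC(C)(C)O)c(OC)c1 | intermediate
7 | rac-6-[2-methoxy-4-(methoxymethoxy)phenyl]-2,2,4,4-tetramethyl-1,3-dioxane | COCOc1ccc(C2CC(C)(C)OC(C)(C)O2)c(OC)c1 | intermediate
8 | 3-hydroxy-5-methylbenzoic acid | Cc1cc(O)cc(C(=O)O)c1 | starting material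
9 | methoxymethyl 3-(methoxymethoxy)-5-methylbenzoate | COCOC(=O)c1cc(C)cc(OCOC)c1 | intermediate
10 | [3-(methoxymethoxy)-5-methylphenyl]methanol | COCOc1cc(C)cc(CO)c1 | intermediate
11 | lithium [2-lithio-3-(methoxymethoxy)-5-methylphenyl]methanolate | [Li]OCc1cc(C)cc(OCOC)c1[Li] | intermediate (not isolated)
12 | [2-iodo-3-(methoxymethoxy)-5-methylphenyl]methanol | COCOc1cc(C)cc(CO)c1I | intermediate
13 | tert-butyl{[2-iodo-3-(methoxymethoxy)-5-methylphenyl]methoxy}diphenylsilane | COCOc1cc(C)cc(CO[Si](c2ccccc2)(c2ccccc2)C(C)(C)C)c1I | intermediate
14 | [2-{[tert-butyl(diphenyl)silyl]oxymethyl}-6-(methoxymethoxy)-4-methylphenyl]magnesium chloride | COCOc1cc(C)cc(CO[Si](c2ccccc2)(c2ccccc2)C(C)(C)C)c1[Mg]Cl | intermediate (not isolated)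
15 | 2-{[tert-butyl(diphenyl)silyl]oxymethyl}-6-(methoxymethoxy)-4-methylbenzaldehyde | COCOc1cc(C)cc(CO[Si](c2ccccc2)(c2ccccc2)C(C)(C)C)c1C=O | intermediate
16 | [2-methoxy-6-(methoxymethoxy)-3-(2,2,6,6-tetramethyl-1,3-dioxan-4-yl)phenyl]lithium (racemic) | COCOc1ccc(C2CC(C)(C)OC(C)(C)O2)c(OC)c1[Li] | intermediate (not isolated)
17 | {2-[(tert-butyldiphenylsilyl)oxymethyl]-6-(methoxymethoxy)-4-methylphenyl}[2-methoxy-6-(methoxymethoxy)-3-(2,2,6,6-tetramethyl-1,3-dioxan-4-yl)phenyl]methanol (diastereomer mixture) | COCOc1ccc(C2CC(C)(C)OC(C)(C)O2)c(OC)c1C(O)c1c(OCOC)cc(C)cc1CO[Si](c1ccccc1)(c1ccccc1)C(C)(C)C | intermediate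
18 | 1-[3-({2-[(tert-butyldiphenylsilyl)oxymethyl]-6-(methoxymethoxy)-4-methylphenyl}(hydroxy)methyl)-2-methoxy-4-(methoxymethoxy)phenyl]-3-methylbutane-1,3-diol (diastereomer mixture) | COCOc1ccc(C(O)CC(C)(C)O)c(OC)c1C(O)c1c(OCOC)cc(C)cc1CO[Si](c1ccccc1)(c1ccccc1)C(C)(C)C | intermediate
19 | 1-[3-{2-[(tert-butyldiphenylsilyl)oxymethyl]-6-(methoxymethoxy)-4-methylbenzoyl}-2-methoxy-4-(methoxymethoxy)phenyl]-3-hydroxy-3-methylbutan-1-one | COCOc1ccc(C(=O)CC(C)(C)O)c(OC)c1C(=O)c1c(OCOC)cc(C)cc1CO[Si](c1ccccc1)(c1ccccc1)C(C)(C)C | intermediate
20 | 1-[3-{2-[(tert-butyldiphenylsilyl)oxymethyl]-6-(methoxymethoxy)-4-methylbenzoyl}-2-methoxy-4-(methoxymethoxy)phenyl]-3-methyl-3-(triethylsilyloxy)butan-1-one | COCOc1ccc(C(=O)CC(C)(C)O[Si](CC)(CC)CC)c(OC)c1C(=O)c1c(OCOC)cc(C)cc1CO[Si](c1ccccc1)(c1ccccc1)C(C)(C)C | intermediate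
21 | 1-[3-{2-[(tert-butyldiphenylsilyl)oxymethyl]-4-methyl-6-(trimethylsilyloxy)benzoyl}-2-methoxy-4-(trimethylsilyloxy)phenyl]-3-methyl-3-(triethylsilyloxy)butan-1-one | C[Si](C)(C)Oc1ccc(C(=O)CC(C)(C)O[Si](CC)(CC)CC)c(OC)c1C(=O)c1c(O[Si](C)(C)C)cc(C)cc1CO[Si](c1ccccc1)(c1ccccc1)C(C)(C)C | intermediate (not isolated)
22 | 1-[3-{2-[(tert-butyldiphenylsilyl)oxymethyl]-6-hydroxy-4-methylbenzoyl}-4-hydroxy-2-methoxyphenyl]-3-methyl-3-(triethylsilyloxy)butan-1-one | COc1c(C(=O)CC(C)(C)O[Si](CC)(CC)CC)ccc(O)c1C(=O)c1c(O)cc(C)cc1CO[Si](c1ccccc1)(c1ccccc1)C(C)(C)C | intermediate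
23 | rac-6'-[(tert-butyldiphenylsilyl)oxymethyl]-4-methoxy-4'-methyl-5-[3-methyl-3-(triethylsilyloxy)butanoyl]-3H-spiro[1-benzofuran-2,1'-cyclohexa-3',5'-diene]-2',3-dione (racemic at the spiro carbon) | COc1c(C(=O)CC(C)(C)O[Si](CC)(CC)CC)ccc2OC3(C(=O)c12)C(=O)C=C(C)C=C3CO[Si](c1ccccc1)(c1ccccc1)C(C)(C)C | intermediate
24 | 6-{2-[(tert-butyldiphenylsilyl)oxymethyl]-6-hydroxy-4-methylphenoxy}-2-methoxy-3-[3-methyl-3-(triethylsilyloxy)butanoyl]benzoic acid | COc1c(C(=O)CC(C)(C)O[Si](CC)(CC)CC)ccc(Oc2c(O)cc(C)cc2CO[Si](c2ccccc2)(c2ccccc2)C(C)(C)C)c1C(=O)O | intermediate
25 | 6-{2-[(tert-butyldiphenylsilyl)oxymethyl]-6-hydroxy-4-methylphenoxy}-3-[(1R)-1-hydroxy-3-methyl-3-(triethylsilyloxy)butyl]-2-methoxybenzoic acid | COc1c([C@H](O)CC(C)(C)O[Si](CC)(CC)CC)ccc(Oc2c(O)cc(C)cc2CO[Si](c2ccccc2)(c2ccccc2)C(C)(C)C)c1C(=O)O | intermediate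
26 | 3-[(1R)-1,3-dihydroxy-3-methylbutyl]-6-[2-hydroxy-6-(hydroxymethyl)-4-methylphenoxy]-2-methoxybenzoic acid | COc1c([C@H](O)CC(C)(C)O)ccc(Oc2c(O)cc(C)cc2CO)c1C(=O)O | target

**Step count and risks**

Total: 18 steps. Longest linear sequence: 14 steps (from 8 through steps 5 to 18); the ring A branch from 1 runs 13 steps (steps 1 to 4 and 10 to 18).

Least certain steps:

Step 15 (key step). The phenoxonium ion could be captured at C5' by solvent or by a second molecule instead of by the tethered oxygen. The phenoxyl radicals could couple through carbon. The ortho-dienone could dimerise by [4+2] cycloaddition or be oxidised further at the electrode. The fallback replaces electron transfer at an electrode by a two-electron oxidant that binds the phenol first: PhI(OAc)2 in CH2Cl2/HFIP at -20 °C exchanges a ligand for the ring B phenol, and the ring A oxygen then displaces iodobenzene at C1' within the same molecule. It sets out from 22 and comes back to the route at 23, which would be taken into step 16 without concentration; no new compound lies on its way.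

Step 16. The enolisable side-chain ketone could lose the β-silyloxy group by elimination, hydroxide could attack the dienone carbonyl instead of the five-ring ketone, or the silyl ethers could be partly lost at high pH. The fallback opens the spiro ring by alcoholysis instead of hydrolysis. From 23, 2-(trimethylsilyl)ethanol with catalytic DMAP in CH2Cl2 at 0 °C should give the 2-(trimethylsilyl)ethyl ester of the diaryl ether, F1, by the same retro-Claisen path under nearly neutral conditions. Transfer hydrogenation as in step 17 would give the R carbinol ester, F2. TBAF then removes the ester group together with both silyl ethers and comes back to the route at 26.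

Step 17. The ketone is flanked by a methoxy group that is itself crowded by the carboxylate, and it carries a β-quaternary carbon, so hydride transfer could be slow and facial discrimination could fall; the carboxylate could also bind the ruthenium centre. The fallback uses a stoichiometric chiral borane instead of a catalyst. From 24, excess (+)-B-chlorodiisopinocampheylborane in THF at -25 °C, followed by a diethanolamine work-up, transfers hydride through a cyclic six-membered transition state in which the aryl group takes the less crowded position. It should give the R alcohol, by analogy with acetophenone, and returns to the route at 25; no new compound lies on its way.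

Step 14. Silyl exchange at the tertiary triethylsilyl ether or incomplete cleavage of the crowded ring A acetal could give mixtures. The fallback changes the order of operations. From 19, HCl in MeOH at 0 °C to rt removes both methoxymethyl groups before any silyl group is on the tertiary oxygen and gives the bisphenol with the free tertiary alcohol, F3. Excess TESOTf with 2,6-lutidine silylates all three hydroxyls to the tris(triethylsilyl) compound, F4. K2CO3 in MeOH at 0 °C cleaves only the two aryl silyl ethers and returns to the route at 22.

Step 7. Deprotonation could occur in part at C4 (between the methoxymethoxy and methyl groups), or dilithiation could stall, giving isomeric iodides. The fallback moves the metalation to the carboxylic acid oxidation level. From 9, LiOH in THF/H2O cleaves the ester to 3-(methoxymethoxy)-5-methylbenzoic acid, F5. Lithium 2,2,6,6-tetramethylpiperidide (2.2 equiv) in THF, -78 to 0 °C, then iodine, gives 2-iodo-3-(methoxymethoxy)-5-methylbenzoic acid, F6, the carboxylate and the acetal oxygen jointly acidifying C2. BH3·THF reduces the acid and returns to the route at 12.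

**Further compounds**

F0 | step 15 | none | none
F1 | step 16 | 2-(trimethylsilyl)ethyl 6-{2-[(tert-butyldiphenylsilyl)oxymethyl]-6-hydroxy-4-methylphenoxy}-2-methoxy-3-[3-methyl-3-(triethylsilyloxy)butanoyl]benzoate | COc1c(C(=O)CC(C)(C)O[Si](CC)(CC)CC)ccc(Oc2c(O)cc(C)cc2CO[Si](c2ccccc2)(c2ccccc2)C(C)(C)C)c1C(=O)OCC[Si](C)(C)C
F2 | step 16 | 2-(trimethylsilyl)ethyl 6-{2-[(tert-butyldiphenylsilyl)oxymethyl]-6-hydroxy-4-methylphenoxy}-3-[(1R)-1-hydroxy-3-methyl-3-(triethylsilyloxy)butyl]-2-methoxybenzoate | COc1c([C@H](O)CC(C)(C)O[Si](CC)(CC)CC)ccc(Oc2c(O)cc(C)cc2CO[Si](c2ccccc2)(c2ccccc2)C(C)(C)C)c1C(=O)OCC[Si](C)(C)C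
F0 | step 17 | none | none
F3 | step 14 | 1-[3-{2-[(tert-butyldiphenylsilyl)oxymethyl]-6-hydroxy-4-methylbenzoyl}-4-hydroxy-2-methoxyphenyl]-3-hydroxy-3-methylbutan-1-one | COc1c(C(=O)CC(C)(C)O)ccc(O)c1C(=O)c1c(O)cc(C)cc1CO[Si](c1ccccc1)(c1ccccc1)C(C)(C)C
F4 | step 14 | 1-[3-{2-[(tert-butyldiphenylsilyl)oxymethyl]-4-methyl-6-(triethylsilyloxy)benzoyl}-2-methoxy-4-(triethylsilyloxy)phenyl]-3-methyl-3-(triethylsilyloxy)butan-1-one | COc1c(C(=O)CC(C)(C)O[Si](CC)(CC)CC)ccc(O[Si](CC)(CC)CC)c1C(=O)c1c(O[Si](CC)(CC)CC)cc(C)cc1CO[Si](c1ccccc1)(c1ccccc1)C(C)(C)C
F5 | step 7 | 3-(methoxymethoxy)-5-methylbenzoic acid | COCOc1cc(C)cc(C(=O)O)c1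
F6 | step 7 | 2-iodo-3-(methoxymethoxy)-5-methylbenzoic acid | COCOc1cc(C)cc(C(=O)O)c1I
A1 | alternative 1 | tert-butyl 6-{[4-(allyloxy)-2,4-dioxobutyl]oxy}-2-methoxy-3-[(4R)-2,2,6,6-tetramethyl-1,3-dioxan-4-yl]benzoate | COc1c([C@H]2CC(C)(C)OC(C)(C)O2)ccc(OCC(=O)CC(=O)OCC=C)c1C(=O)OC(C)(C)C
A2 | alternative 1 | methyl (E)-2-oxopent-3-enoate | C/C=C/C(=O)C(=O)OC
A3 | alternative 1 | 2-aryloxycyclohex-2-enone with C6'–CO2Me, C4'–CH3, C3'–CO2allyl and C2'=O, aryl being ring A as its tert-butyl ester with the (4R)-dioxanyl side chain (mixture at C3' and C4') | COc1c([C@H]2CC(C)(C)OC(C)(C)O2)ccc(OC2=C(C(=O)OC)CC(C)C(C(=O)OCC=C)C2=O)c1C(=O)OC(C)(C)C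
A4 | alternative 2 | 3-methoxy-4-[(4R)-2,2,6,6-tetramethyl-1,3-dioxan-4-yl]-2-(trimethylsilyl)phenyl trifluoromethanesulfonate | COc1c([C@H]2CC(C)(C)OC(C)(C)O2)ccc(OS(=O)(=O)C(F)(F)F)c1[Si](C)(C)C
A5 | alternative 2 | 2-(allyloxy)-6-{[tert-butyl(dimethyl)silyl]oxymethyl}-4-methylphenol | Cc1cc(OCC=C)c(O)c(CO[Si](C)(C)C(C)(C)C)c1
A6 | alternative 2 | 6-[2-(allyloxy)-6-{[tert-butyl(dimethyl)silyl]oxymethyl}-4-methylphenoxy]-2-methoxy-3-[(4R)-2,2,6,6-tetramethyl-1,3-dioxan-4-yl]benzoic acid | COc1c([C@H]2CC(C)(C)OC(C)(C)O2)ccc(Oc2c(OCC=C)cc(C)cc2CO[Si](C)(C)C(C)(C)C)c1C(=O)O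
A7 | alternative 3 | (E)-1-diazo-4-[(4R)-2,2,6,6-tetramethyl-1,3-dioxan-4-yl]but-3-en-2-one | [N-]=[N+]=CC(=O)/C=C/[C@H]1CC(C)(C)OC(C)(C)O1
A8 | alternative 3 | {[3-(allyloxy)-2-({3-[(4-methoxybenzyl)oxy]prop-1-yn-1-yl}oxy)-5-methylphenyl]methoxy}(tert-butyl)dimethylsilane | COc1ccc(COCC#COc2c(OCC=C)cc(C)cc2CO[Si](C)(C)C(C)(C)C)cc1
A9 | alternative 3 | 3-[2-(allyloxy)-6-{[tert-butyl(dimethyl)silyl]oxymethyl}-4-methylphenoxy]-2-{[(4-methoxybenzyl)oxy]methyl}-6-[(4R)-2,2,6,6-tetramethyl-1,3-dioxan-4-yl]phenol | Oc1c([C@H]2CC(C)(C)OC(C)(C)O2)ccc(Oc2c(OCC=C)cc(C)cc2CO[Si](C)(C)C(C)(C)C)c1COCc1ccc(OC)cc1
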